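## The problem

The target is a 5,6,7,8-tetrahydro-1H-isochromen-8-one. Cyclohexenone ring A and 2H-pyran ring B share the tetrasubstituted C4a=C8a double bond, so that O2–C3=C4–C4a=C8a–C8=O is one continuous push–pull chain. Ring A carries a cis pair of carbinols next to the C8 ketone: C6 (secondary, esterified by orsellinic acid) and C7 (tertiary, methyl-bearing, 6R,7R). C3 carries a trans (2S,3R)-3-methyloxirane. The ring A pair and the epoxide are too far apart to control one another, so each must come from its own enantiopure source; C7 is quaternary and cannot be corrected later. The dienyl ether with an epoxide on C3 is an alkoxy-substituted vinyl oxirane and will not survive acid. The α-ketol/β-acyloxy ketone array is open to retro-aldol cleavage and acyl shift under strong base, and the hindered aryl ester cannot pass through hydride, organolithium or titanium alkylidene steps. The structural feature that opens the synthesis is that C3=C4 is an enol ether double bond whose two carbons sit on arms held cis by C4a=C8a: C4 can come from a vinyl group on C4a and C3 from a 1-alkoxyvinyl group on O2.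

## Retrosynthesis

**C6 ester (28 ⇒ 27 ⇒ 23 + 25).** The aryl ester C6–O bond is cut first. The ester would not survive the reductions and the carbonyl methylenation used earlier, and in diol 23 the secondary C6 hydroxyl is the only acylable one beside the tertiary C7 hydroxyl. Orsellinic acid 24 is carried as its persilylated form 25 and activated as aroyl chloride 26. The forward step must acylate a hindered alcohol under mild base, and the last step must remove two aryl silyl ethers with buffered fluoride.

**C8 oxidation level (23 ⇒ 22 ⇒ 21).** The C8 ketone is traced to an allylic silyl ether, because an ester methylenation earlier in the route would also attack a ketone. One fluoride treatment of 21 should free triol 22, and MnO2 should oxidize only the allylic C8 carbinol. This costs two steps but needs no differentiated protecting groups on ring A.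

**C3=C4 by metathesis (21 ⇒ 20).** Ring B is opened at the enol ether double bond. The alternatives are acid-driven cyclodehydration of a C1 alcohol onto a C3 ketone or an oxa-electrocyclization, and both put acid or heat next to the epoxide. Metathesis is neutral, forms only this bond, and leaves triene 20 with ring A complete.

**Enol ether from an ester (20 ⇒ 19 ⇒ 15 + 18).** The 1-alkoxyvinyl group is the methylenation product of glycidic ester 19, which is cut at the acyl–oxygen bond into dienyl alcohol 15 and epoxy acid 18. This brings the epoxide in as a complete, enantiopure unit and makes the union an ordinary esterification. The methylenation must tolerate an epoxide and a diene.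

**Epoxy acid (18 ⇒ 17 ⇒ 16).** Acid 18 is the oxidation product of epoxy alcohol 17, the Sharpless epoxide of (E)-but-2-en-1-ol 16. Both epoxide stereocentres are set in one catalytic step.

**Tetrasubstituted alkene of ring A (15 ⇒ 14 ⇒ 13 ⇒ 12).** The C4a vinyl group is a methylenated aldehyde (14 from enal 13), and the primary silyl ether of 14 is cleaved selectively to 15. Enal 13 is cut at C4a=C8a by an aldol condensation of keto aldehyde 12. A condensation is preferred to a metathesis or enyne metathesis, which would have to form a tetrasubstituted alkene. It is also preferred to cross-coupling on a 1,3-dione, where regiochemistry and the C1 carbon are unsolved. The aldol must occur through the aldehyde enamine onto the ketone.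

**C8–C8a bond and protecting-group change (12 ⇒ 11 ⇒ 10 ⇒ 9 ⇒ 8 ⇒ 7).** The ketone of 12 is an ozonized 1,1-disubstituted alkene and the aldehyde is a reduced nitrile (11, 10). The alkene with its CH2O arm comes from addition of a 2-metallated allyl alkoxide to aldehyde 7, which gives diol 8. Between these points the acetonide is exchanged for silyl ethers (9, 10), since the final deprotection must be by fluoride. The C8 configuration is irrelevant.

**C5–C4a bond and chiral pool (7 ⇒ 6 ⇒ 4 ⇒ 3 ⇒ 2 ⇒ 1).** Aldehyde 7 is the ozonolysis product of vinyl dioxolane 6. The two-carbon nitrile arm of 6 is attached by SN2 displacement of primary triflate 5, made from alcohol 4. Alcohol 4 is the Wittig product of lactol 3, obtained from acetonide 2 of 2-C-methyl-D-erythrono-1,4-lactone 1. The lactone supplies C6 and C7 with the correct absolute and relative configuration, C8 as its carbonyl carbon and C5 as its CH2O carbon. The vinyl group masks C8 while C5 is extended.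

## Roads not taken

**Alternative 1:** The cut removes the two C–O bonds at C6 and C7. The aromatic acid A1 (3-oxoisochromane-7-carboxylic acid) would be dihydroxylated ipso,ortho by whole cells expressing a benzoate 1,2-dioxygenase to give cis-dihydrodiol acid A2.
- Merits: one aqueous step turns a flat bicyclic aromatic into an enantiopure ring A with both oxygens, the quaternary centre and ring B's carbon frame. In step count to a cis-diol this is clearly better than the thirteen steps to 15.
- Weak points: acceptance of a ring-fused benzoate by the enzyme is uncertain, and its facial sense cannot be tuned. The carboxyl on C7 must be reduced to methyl on a diene that aromatizes by loss of water or CO2. The C5=C4a/C8a=C8 diene must be moved to C4a=C8a with oxygen placed on C8. The lactone carbonyl must still become an enol ether carrying the epoxide.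
- Comparison: the enzymatic step wins on brevity and on atom economy. Against this the chosen plan sets a C7 methyl and C6/C7 configuration taken unchanged from lactone 1, and a sequence in which no intermediate can aromatize.

**Alternative 2:** The cut is C4a–C5. Iodo ynone A3 would cyclize by iodine-atom transfer: the primary C5 radical adds 6-endo to the ynone β-carbon and the vinyl radical takes iodine, giving α-iodo enone A4.
- Merits: the C8 ketone comes straight from the lactone carbonyl, with no reduction and re-oxidation. The C3 side chain with the epoxide is attached convergently as an acetylide, and the iodide on C8a is a ready handle for the C1 carbon. Ring A is reached in fewer steps than here.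
- Weak points: 5-exo closure competes with the 6-endo mode. After A4, ring B must still be closed by C1–O–C3 bond formation. That requires a C3 ketone beside the epoxide and a cyclodehydration, the one operation the epoxy dienyl ether tolerates least.
- Comparison: alternative 2 is the better plan for ring A. The chosen plan answers with a neutral, ruthenium-catalysed formation of the enol ether in which C3 never passes through a ketone.

**Alternative 3:** The cut is C6–C7. Acetyl carbinol A5, a cyclopenta[c]pyran, would undergo α-ketol rearrangement with Al(OC(CH3)3)3: C6 migrates from C8 to the acetyl carbon, giving six-membered ketol A6.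
- Merits: one step creates the C7 carbinol with its methyl group, the C8 ketone and ring A. A6 is only a desilylation away from 23, so the endgame is shorter than here and needs no oxidation-state change at C8.
- Weak points: the configuration at C7 depends on the C8 carbinol configuration of A5 and on a chelated transition state. The alkenyl carbon C8a can migrate in place of C6, and the rearrangement is reversible. A Lewis-acidic aluminium alkoxide must be applied to the complete epoxy dienyl ether. A5 itself needs a separate enantioselective synthesis.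
- Comparison: alternative 3 concentrates the risk in one late, stereochemically uncertain step. The chosen plan spends more steps but fixes C6 and C7 from the first compound and exposes the sensitive ring B to only four mild reactions.

Key step: step 18

Remarks on the chemistry:
- Locants C1–C8a follow the isochromene numbering of the target throughout.
- Compounds 8–22 are written with the (8S) configuration (8R in 12) that Felkin–Anh addition in step 6 should favour. This centre lies next to a ketone in 12 and may epimerize in step 11; it becomes the C8 ketone in step 20, so either epimer serves.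
- Lactol 3 is a mixture of anomers.

## Steps

Step 1
Reactants: 1 2-C-methyl-D-erythrono-1,4-lactone
Product: 2 2,3-O-isopropylidene-2-C-methyl-D-erythrono-1,4-lactone
Conditions: Me2C(OMe)2, TsOH·H2O (cat.), acetone, rt
Reagents that add atoms: 2,2-dimethoxypropane, COC(C)(C)OC
Why: Acid-catalysed transacetalization ties the cis-diol into a cis-fused dioxolane; both carbinol centres are untouched.

Step 2
Reactants: 2 2,3-O-isopropylidene-2-C-methyl-D-erythrono-1,4-lactone
Product: 3 2,3-O-isopropylidene-2-C-methyl-D-erythrofuranose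
Conditions: iBu2AlH, CH2Cl2, −78 °C; aq. potassium sodium tartrate
Reagents that add atoms: none
Why: Partial reduction of a γ-lactone; the tetrahedral aluminium alkoxide is stable at −78 °C, so the reduction should stop at the lactol.

Step 3
Reactants: 3 2,3-O-isopropylidene-2-C-methyl-D-erythrofuranose
Product: 4 [(4R,5S)-5-ethenyl-2,2,5-trimethyl-1,3-dioxolan-4-yl]methanol
Conditions: Ph3PCH3Br, KOC(CH3)3, THF, 0 → 50 °C
Reagents that add atoms: methyltriphenylphosphonium bromide, C[P+](c1ccccc1)(c1ccccc1)c1ccccc1.[Br-]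
Why: Wittig methylenation of the hydroxy aldehyde in equilibrium with the lactol masks C8 as a vinyl group and frees the primary C5 hydroxyl; the aldehyde α-carbon is quaternary and cannot epimerize.

Step 4
Reactants: 4 [(4R,5S)-5-ethenyl-2,2,5-trimethyl-1,3-dioxolan-4-yl]methanol
Product: 6 3-[(4R,5S)-5-ethenyl-2,2,5-trimethyl-1,3-dioxolan-4-yl]propanenitrile, via primary triflate 5 (not isolated)
Conditions: Tf2O, pyridine, CH2Cl2, −40 °C; then LiCH2CN (MeCN, n-BuLi), THF, −78 → −30 °C
Reagents that add atoms: acetonitrile, CC#N (as LiCH2CN); trifluoromethanesulfonic anhydride, O=S(=O)(OS(=O)(=O)C(F)(F)F)C(F)(F)F (retained only in 5)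
Why: Triflation followed by SN2 displacement with lithioacetonitrile forms the C5–C4a bond at a primary carbon; no stereocentre takes part.

Step 5
Reactants: 6 3-[(4R,5S)-5-ethenyl-2,2,5-trimethyl-1,3-dioxolan-4-yl]propanenitrile
Product: 7 3-[(4R,5R)-5-formyl-2,2,5-trimethyl-1,3-dioxolan-4-yl]propanenitrile
Conditions: O3, CH2Cl2, −78 °C; PPh3, → rt
Reagents that add atoms: ozone, [O-][O+]=O
Why: Ozonolysis with reductive work-up unmasks the C8 aldehyde; nitrile and acetal are inert and the aldehyde is not enolizable.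

Step 6
Reactants: 7 3-[(4R,5R)-5-formyl-2,2,5-trimethyl-1,3-dioxolan-4-yl]propanenitrile
Product: 8 3-{(4R,5S)-5-[(1S)-1-hydroxy-2-(hydroxymethyl)prop-2-en-1-yl]-2,2,5-trimethyl-1,3-dioxolan-4-yl}propanenitrile
Conditions: CH2=C(Br)CH2OH, t-BuLi (3 equiv), Et2O, −78 → 0 °C; then 7, −78 °C; H2O
Reagents that add atoms: 2-bromoprop-2-en-1-ol, OCC(Br)=C
Why: 1,2-Addition of the alkenyllithium made by bromine–lithium exchange forms C8–C8a and brings in C1 as a free alcohol; addition to the aldehyde at −78 °C should outrun deprotonation next to the nitrile. Felkin–Anh attack anti to the dioxolane C–O bond should favour the (8S) carbinol, a centre that is removed later.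

Step 7
Reactants: 8 3-{(4R,5S)-5-[(1S)-1-hydroxy-2-(hydroxymethyl)prop-2-en-1-yl]-2,2,5-trimethyl-1,3-dioxolan-4-yl}propanenitrile
Product: 9 (4R,5R,6S)-4,5,6,8-tetrahydroxy-5-methyl-7-methylideneoctanenitrile
Conditions: AcOH/H2O (4:1), 45 °C
Reagents that add atoms: none
Why: Mild aqueous acid hydrolyses the isopropylidene acetal at a stage where no acid-labile group is present, so that all later deprotection can be done with fluoride.

Step 8
Reactants: 9 (4R,5R,6S)-4,5,6,8-tetrahydroxy-5-methyl-7-methylideneoctanenitrile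
Product: 10 (4R,5R,6S)-5-methyl-7-methylidene-4,5,6,8-tetrakis(triethylsilyloxy)octanenitrile
Conditions: Et3SiOTf, 2,6-lutidine, CH2Cl2, −78 → 0 °C
Reagents that add atoms: triethylsilyl trifluoromethanesulfonate, CC[Si](CC)(CC)OS(=O)(=O)C(F)(F)F
Why: The silyl triflate silylates all four hydroxyls, the tertiary one included, in one operation.

Step 9
Reactants: 10 (4R,5R,6S)-5-methyl-7-methylidene-4,5,6,8-tetrakis(triethylsilyloxy)octanenitrile
Product: 11 (4R,5R,6S)-5-methyl-7-methylidene-4,5,6,8-tetrakis(triethylsilyloxy)octanal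
Conditions: iBu2AlH, toluene, −78 °C; aq. potassium sodium tartrate, rt
Reagents that add atoms: water, O
Why: Hydride addition to the nitrile stops at the N-aluminoimine, which hydrolyses to the C4 aldehyde on work-up; silyl ethers and the alkene are inert.

Step 10
Reactants: 11 (4R,5R,6S)-5-methyl-7-methylidene-4,5,6,8-tetrakis(triethylsilyloxy)octanal
Product: 12 (4R,5R,6R)-5-methyl-7-oxo-4,5,6,8-tetrakis(triethylsilyloxy)octanal
Conditions: O3, CH2Cl2, −78 °C; PPh3, → rt
Reagents that add atoms: ozone, [O-][O+]=O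
Why: Ozonolysis of the 1,1-disubstituted alkene gives the C8a ketone; the aldehyde survives ozone at −78 °C with reductive work-up.

Step 11
Reactants: 12 (4R,5R,6R)-5-methyl-7-oxo-4,5,6,8-tetrakis(triethylsilyloxy)octanal
Product: 13 (3S,4R,5R)-4-methyl-3,4,5-tris(triethylsilyloxy)-2-[(triethylsilyloxy)methyl]cyclohex-1-ene-1-carbaldehyde
Conditions: Bn2NH·CF3CO2H (20 mol%), toluene, 50 °C
Reagents that add atoms: none
Why: Intramolecular aldol condensation: the amine forms an enamine with the unhindered aldehyde, whose α-carbon C4a adds to the activated bis(α-silyloxy) ketone in a 6-(enolexo)-exo-trig closure. Loss of water gives the conjugated tetrasubstituted C4a=C8a enal, closing ring A.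

Step 12
Reactants: 13 (3S,4R,5R)-4-methyl-3,4,5-tris(triethylsilyloxy)-2-[(triethylsilyloxy)methyl]cyclohex-1-ene-1-carbaldehyde
Product: 14 (3S,4R,5R)-1-ethenyl-4-methyl-3,4,5-tris(triethylsilyloxy)-2-[(triethylsilyloxy)methyl]cyclohex-1-ene
Conditions: Ph3PCH3Br, KOC(CH3)3, THF, 0 °C
Reagents that add atoms: methyltriphenylphosphonium bromide, C[P+](c1ccccc1)(c1ccccc1)c1ccccc1.[Br-]
Why: Wittig methylenation of a 2,6-disubstituted cyclohexenecarbaldehyde with the smallest ylide turns C4 into the vinyl carbon needed for metathesis.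

Step 13
Reactants: 14 (3S,4R,5R)-1-ethenyl-4-methyl-3,4,5-tris(triethylsilyloxy)-2-[(triethylsilyloxy)methyl]cyclohex-1-ene
Product: 15 [(4R,5R,6S)-2-ethenyl-5-methyl-4,5,6-tris(triethylsilyloxy)cyclohex-1-en-1-yl]methanol
Conditions: HF·pyridine, pyridine, THF, 0 °C
Reagents that add atoms: none
Why: Buffered HF·pyridine cleaves the primary triethylsilyl ether much faster than the hindered secondary and tertiary ones, freeing only the C1 hydroxyl.

Step 14
Reactants: 16 (E)-but-2-en-1-ol
Product: 17 [(2R,3R)-3-methyloxiran-2-yl]methanol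
Conditions: Ti(OiPr)4 (5 mol%), D-(−)-diisopropyl tartrate (6 mol%), t-BuOOH, 4 Å MS, CH2Cl2, −20 °C
Reagents that add atoms: tert-butyl hydroperoxide, CC(C)(C)OO
Why: Sharpless asymmetric epoxidation; with the D-tartrate the titanium-bound peroxide delivers oxygen to the face of the (E)-allylic alcohol that gives the (2R,3R) trans-epoxide, setting both epoxide centres.

Step 15
Reactants: 17 [(2R,3R)-3-methyloxiran-2-yl]methanol
Product: 18 (2S,3R)-3-methyloxirane-2-carboxylic acid
Conditions: RuCl3·xH2O (2 mol%), NaIO4, CCl4/MeCN/H2O, rt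
Reagents that add atoms: water, O; sodium periodate, [Na+].[O-]I(=O)(=O)=O (terminal oxidant for RuO4)
Why: RuO4 generated in situ oxidizes the primary alcohol to the acid without opening the epoxide; the descriptor at C2 changes only because the substituent ranking changes.

Step 16
Reactants: 15 [(4R,5R,6S)-2-ethenyl-5-methyl-4,5,6-tris(triethylsilyloxy)cyclohex-1-en-1-yl]methanol; 18 (2S,3R)-3-methyloxirane-2-carboxylic acid
Product: 19 [(4R,5R,6S)-2-ethenyl-5-methyl-4,5,6-tris(triethylsilyloxy)cyclohex-1-en-1-yl]methyl (2S,3R)-3-methyloxirane-2-carboxylate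
Conditions: DCC, DMAP (cat.), CH2Cl2, 0 °C → rt
Reagents that add atoms: none
Why: Steglich esterification of an unhindered primary allylic alcohol; the conditions are neutral and leave the epoxide and its α-stereocentre intact.

Step 17
Reactants: 19 [(4R,5R,6S)-2-ethenyl-5-methyl-4,5,6-tris(triethylsilyloxy)cyclohex-1-en-1-yl]methyl (2S,3R)-3-methyloxirane-2-carboxylate
Product: 20 (2S,3R)-2-(1-{[(4R,5R,6S)-2-ethenyl-5-methyl-4,5,6-tris(triethylsilyloxy)cyclohex-1-en-1-yl]methoxy}ethenyl)-3-methyloxirane
Conditions: Cp2TiMe2, toluene/THF, 70 °C, dark; filtration through basic alumina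
Reagents that add atoms: dimethyltitanocene, [CH3-].[CH3-].[Ti+4].c1cc[cH-]c1.c1cc[cH-]c1
Why: Petasis methylenation: thermally generated Cp2Ti=CH2 adds to the activated ester carbonyl and the oxatitanacyclobutane collapses to the enol ether. The reagent is not Lewis acidic, which should spare the epoxide, and the silyl ethers are inert.

Step 18
Reactants: 20 (2S,3R)-2-(1-{[(4R,5R,6S)-2-ethenyl-5-methyl-4,5,6-tris(triethylsilyloxy)cyclohex-1-en-1-yl]methoxy}ethenyl)-3-methyloxirane
Product: 21 (6R,7R,8S)-7-methyl-3-[(2S,3R)-3-methyloxiran-2-yl]-6,7,8-tris(triethylsilyloxy)-5,6,7,8-tetrahydro-1H-isochromene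
Conditions: (H2IMes)(PCy3)Cl2Ru=CHPh (second-generation Grubbs catalyst, 10 mol%), toluene (2 mM), 70 °C
Reagents that add atoms: none
Why: Ring-closing olefin metathesis of an olefinic enol ether, the known way from methylenated esters to cyclic enol ethers. The benzylidene catalyst should initiate at the only monosubstituted alkene, the C4a vinyl group, placing ruthenium on C4 with loss of styrene. This alkylidene adds across the 1,1-disubstituted enol ether to a ruthenacyclobutane that collapses to the C3=C4 double bond and Ru=CH2, which carries the cycle with loss of ethene. Ring B closes as a six-membered ring in which both alkene carbons become ring members; the C4a=C8a double bond holds the two arms cis, so closure should outrun dimerization at high dilution. No stereocentre is formed, and C6, C7, C8 and the epoxide carbons are untouched under the neutral conditions. The selectivity required is initiation at the vinyl group before the enol ether, since a ruthenium alkoxycarbene formed there propagates poorly; the difference between a monosubstituted alkene and an oxygenated 1,1-disubstituted one secures it.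

Step 19
Reactants: 21 (6R,7R,8S)-7-methyl-3-[(2S,3R)-3-methyloxiran-2-yl]-6,7,8-tris(triethylsilyloxy)-5,6,7,8-tetrahydro-1H-isochromene
Product: 22 (6R,7R,8S)-7-methyl-3-[(2S,3R)-3-methyloxiran-2-yl]-5,6,7,8-tetrahydro-1H-isochromene-6,7,8-triol
Conditions: Bu4NF, THF, 0 °C → rt; crude product used directly
Reagents that add atoms: none
Why: Fluoride cleaves all three silyl ethers under basic conditions that the epoxy dienyl ether tolerates; the ionizable C8 allylic alcohol is not chromatographed.

Step 20
Reactants: 22 (6R,7R,8S)-7-methyl-3-[(2S,3R)-3-methyloxiran-2-yl]-5,6,7,8-tetrahydro-1H-isochromene-6,7,8-triol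
Product: 23 (6R,7R)-6,7-dihydroxy-7-methyl-3-[(2S,3R)-3-methyloxiran-2-yl]-6,7-dihydro-1H-isochromen-8(5H)-one
Conditions: MnO2, CH2Cl2, rt
Reagents that add atoms: none
Why: MnO2 oxidizes only the allylic C8 carbinol, giving the vinylogous ester ketone; the saturated C6 and tertiary C7 hydroxyls are inert, and the C8 epimer question disappears.

Step 21
Reactants: 24 orsellinic acid
Product: 25 tert-butyldimethylsilyl 2,4-bis(tert-butyldimethylsilyloxy)-6-methylbenzoate
Conditions: t-BuMe2SiCl, imidazole, DMF, rt
Reagents that add atoms: tert-butylchlorodimethylsilane, CC(C)(C)[Si](C)(C)Cl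
Why: Exhaustive silylation protects both phenols and turns the acid into a silyl ester that can be converted directly into the acid chloride.

Step 22
Reactants: 25 tert-butyldimethylsilyl 2,4-bis(tert-butyldimethylsilyloxy)-6-methylbenzoate; 23 (6R,7R)-6,7-dihydroxy-7-methyl-3-[(2S,3R)-3-methyloxiran-2-yl]-6,7-dihydro-1H-isochromen-8(5H)-one
Product: 27 (6R,7R)-7-hydroxy-7-methyl-3-[(2S,3R)-3-methyloxiran-2-yl]-8-oxo-5,6,7,8-tetrahydro-1H-isochromen-6-yl 2,4-bis(tert-butyldimethylsilyloxy)-6-methylbenzoate, via aroyl chloride 26 (not isolated)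
Conditions: (COCl)2, DMF (cat.), CH2Cl2, 0 °C → rt; then 23, DMAP, Et3N, CH2Cl2, 0 °C → rt
Reagents that add atoms: oxalyl chloride, O=C(Cl)C(Cl)=O (chlorine retained only in 26)
Why: The silyl ester gives the acid chloride under neutral conditions; DMAP-mediated acylation takes the secondary C6 hydroxyl in preference to the tertiary C7 hydroxyl, and excess amine keeps the medium free of acid.

Step 23
Reactants: 27 (6R,7R)-7-hydroxy-7-methyl-3-[(2S,3R)-3-methyloxiran-2-yl]-8-oxo-5,6,7,8-tetrahydro-1H-isochromen-6-yl 2,4-bis(tert-butyldimethylsilyloxy)-6-methylbenzoate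
Product: 28 (6R,7R)-7-hydroxy-7-methyl-3-[(2S,3R)-3-methyloxiran-2-yl]-8-oxo-5,6,7,8-tetrahydro-1H-isochromen-6-yl 2,4-dihydroxy-6-methylbenzoate (CNP0323247.1)
Conditions: Bu4NF, AcOH (1:1), THF, 0 °C
Reagents that add atoms: none
Why: Aryl silyl ethers are cleaved rapidly by acetic-acid-buffered fluoride, conditions too mild to open the epoxide, hydrolyse the enol ether or move the acyl group.

## Compound list

1 | 2-C-methyl-D-erythrono-1,4-lactone, (3R,4R)-3,4-dihydroxy-3-methyloxolan-2-one | O[C@@H]1COC(=O)[C@]1(C)O | starting material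
2 | 2,3-O-isopropylidene-2-C-methyl-D-erythrono-1,4-lactone, (3aR,6aR)-2,2,3a-trimethyl-6,6a-dihydro-3aH-furo[3,4-d][1,3]dioxol-4-one | CC1(C)O[C@@H]2COC(=O)[C@]2(C)O1 | intermediate
3 | 2,3-O-isopropylidene-2-C-methyl-D-erythrofuranose (anomer mixture) | CC1(C)O[C@@H]2COC(O)[C@]2(C)O1 | intermediate
4 | [(4R,5S)-5-ethenyl-2,2,5-trimethyl-1,3-dioxolan-4-yl]methanol | CC1(C)O[C@H](CO)[C@](C)(C=C)O1 | intermediate
5 | [(4R,5S)-5-ethenyl-2,2,5-trimethyl-1,3-dioxolan-4-yl]methyl trifluoromethanesulfonate | CC1(C)O[C@H](COS(=O)(=O)C(F)(F)F)[C@](C)(C=C)O1 | intermediate (not isolated)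
6 | 3-[(4R,5S)-5-ethenyl-2,2,5-trimethyl-1,3-dioxolan-4-yl]propanenitrile | CC1(C)O[C@H](CCC#N)[C@](C)(C=C)O1 | intermediate
7 | 3-[(4R,5R)-5-formyl-2,2,5-trimethyl-1,3-dioxolan-4-yl]propanenitrile | CC1(C)O[C@H](CCC#N)[C@](C)(C=O)O1 | intermediate
8 | 3-{(4R,5S)-5-[(1S)-1-hydroxy-2-(hydroxymethyl)prop-2-en-1-yl]-2,2,5-trimethyl-1,3-dioxolan-4-yl}propanenitrile | CC1(C)O[C@H](CCC#N)[C@](C)([C@@H](O)C(=C)CO)O1 | intermediate
9 | (4R,5R,6S)-4,5,6,8-tetrahydroxy-5-methyl-7-methylideneoctanenitrile | N#CCC[C@@H](O)[C@@](C)(O)[C@@H](O)C(=C)CO | intermediate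
10 | (4R,5R,6S)-5-methyl-7-methylidene-4,5,6,8-tetrakis(triethylsilyloxy)octanenitrile | N#CCC[C@@H](O[Si](CC)(CC)CC)[C@@](C)(O[Si](CC)(CC)CC)[C@@H](O[Si](CC)(CC)CC)C(=C)CO[Si](CC)(CC)CC | intermediate
11 | (4R,5R,6S)-5-methyl-7-methylidene-4,5,6,8-tetrakis(triethylsilyloxy)octanal | O=CCC[C@@H](O[Si](CC)(CC)CC)[C@@](C)(O[Si](CC)(CC)CC)[C@@H](O[Si](CC)(CC)CC)C(=C)CO[Si](CC)(CC)CC | intermediate
12 | (4R,5R,6R)-5-methyl-7-oxo-4,5,6,8-tetrakis(triethylsilyloxy)octanal | O=CCC[C@@H](O[Si](CC)(CC)CC)[C@@](C)(O[Si](CC)(CC)CC)[C@@H](O[Si](CC)(CC)CC)C(=O)CO[Si](CC)(CC)CC | intermediate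
13 | (3S,4R,5R)-4-methyl-3,4,5-tris(triethylsilyloxy)-2-[(triethylsilyloxy)methyl]cyclohex-1-ene-1-carbaldehyde | CC[Si](CC)(CC)O[C@@H]1CC(C=O)=C(CO[Si](CC)(CC)CC)[C@H](O[Si](CC)(CC)CC)[C@]1(C)O[Si](CC)(CC)CC | intermediate
14 | (3S,4R,5R)-1-ethenyl-4-methyl-3,4,5-tris(triethylsilyloxy)-2-[(triethylsilyloxy)methyl]cyclohex-1-ene | CC[Si](CC)(CC)O[C@@H]1CC(C=C)=C(CO[Si](CC)(CC)CC)[C@H](O[Si](CC)(CC)CC)[C@]1(C)O[Si](CC)(CC)CC | intermediate
15 | [(4R,5R,6S)-2-ethenyl-5-methyl-4,5,6-tris(triethylsilyloxy)cyclohex-1-en-1-yl]methanol | CC[Si](CC)(CC)O[C@@H]1CC(C=C)=C(CO)[C@H](O[Si](CC)(CC)CC)[C@]1(C)O[Si](CC)(CC)CC | intermediate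
16 | (E)-but-2-en-1-ol | C/C=C/CO | starting material
17 | [(2R,3R)-3-methyloxiran-2-yl]methanol | OC[C@H]1O[C@@H]1C | intermediate
18 | (2S,3R)-3-methyloxirane-2-carboxylic acid | OC(=O)[C@H]1O[C@@H]1C | intermediate
19 | [(4R,5R,6S)-2-ethenyl-5-methyl-4,5,6-tris(triethylsilyloxy)cyclohex-1-en-1-yl]methyl (2S,3R)-3-methyloxirane-2-carboxylate | CC[Si](CC)(CC)O[C@@H]1CC(C=C)=C(COC(=O)[C@H]2O[C@@H]2C)[C@H](O[Si](CC)(CC)CC)[C@]1(C)O[Si](CC)(CC)CC | intermediate
20 | (2S,3R)-2-(1-{[(4R,5R,6S)-2-ethenyl-5-methyl-4,5,6-tris(triethylsilyloxy)cyclohex-1-en-1-yl]methoxy}ethenyl)-3-methyloxirane | CC[Si](CC)(CC)O[C@@H]1CC(C=C)=C(COC(=C)[C@H]2O[C@@H]2C)[C@H](O[Si](CC)(CC)CC)[C@]1(C)O[Si](CC)(CC)CC | intermediate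
21 | (6R,7R,8S)-7-methyl-3-[(2S,3R)-3-methyloxiran-2-yl]-6,7,8-tris(triethylsilyloxy)-5,6,7,8-tetrahydro-1H-isochromene | CC[Si](CC)(CC)O[C@@H]1CC2=C(COC([C@H]3O[C@@H]3C)=C2)[C@H](O[Si](CC)(CC)CC)[C@]1(C)O[Si](CC)(CC)CC | intermediate
22 | (6R,7R,8S)-7-methyl-3-[(2S,3R)-3-methyloxiran-2-yl]-5,6,7,8-tetrahydro-1H-isochromene-6,7,8-triol | O[C@@H]1CC2=C(COC([C@H]3O[C@@H]3C)=C2)[C@H](O)[C@]1(C)O | intermediate
23 | (6R,7R)-6,7-dihydroxy-7-methyl-3-[(2S,3R)-3-methyloxiran-2-yl]-6,7-dihydro-1H-isochromen-8(5H)-one | O[C@@H]1CC2=C(COC([C@H]3O[C@@H]3C)=C2)C(=O)[C@]1(C)O | intermediate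
24 | orsellinic acid, 2,4-dihydroxy-6-methylbenzoic acid | Cc1cc(O)cc(O)c1C(=O)O | starting material
25 | tert-butyldimethylsilyl 2,4-bis(tert-butyldimethylsilyloxy)-6-methylbenzoate | Cc1cc(O[Si](C)(C)C(C)(C)C)cc(O[Si](C)(C)C(C)(C)C)c1C(=O)O[Si](C)(C)C(C)(C)C | intermediate
26 | 2,4-bis(tert-butyldimethylsilyloxy)-6-methylbenzoyl chloride | Cc1cc(O[Si](C)(C)C(C)(C)C)cc(O[Si](C)(C)C(C)(C)C)c1C(Cl)=O | intermediate (not isolated)
27 | (6R,7R)-7-hydroxy-7-methyl-3-[(2S,3R)-3-methyloxiran-2-yl]-8-oxo-5,6,7,8-tetrahydro-1H-isochromen-6-yl 2,4-bis(tert-butyldimethylsilyloxy)-6-methylbenzoate | Cc1cc(O[Si](C)(C)C(C)(C)C)cc(O[Si](C)(C)C(C)(C)C)c1C(=O)O[C@@H]1CC2=C(COC([C@H]3O[C@@H]3C)=C2)C(=O)[C@]1(C)O | intermediate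
28 | (6R,7R)-7-hydroxy-7-methyl-3-[(2S,3R)-3-methyloxiran-2-yl]-8-oxo-5,6,7,8-tetrahydro-1H-isochromen-6-yl 2,4-dihydroxy-6-methylbenzoate (CNP0323247.1) | Cc1cc(O)cc(O)c1C(=O)O[C@@H]1CC2=C(COC([C@H]3O[C@@H]3C)=C2)C(=O)[C@]1(C)O | target

## Step count and least certain steps

Total step count: 23. Longest linear sequence: 20 steps (1 to 28 through steps 1–13, 16–20, 22 and 23). The epoxy acid branch (steps 14 and 15) and the aryl branch (step 21) join it.

**Step 18 (key step).** The most likely failure is slow initiation at the hindered, conjugated C4a vinyl group. The Ru=CH2 released after each turnover can then be captured by the electron-rich enol ether as a dormant alkoxycarbene, so the catalyst dies before conversion is complete; intermolecular dimerization at the vinyl group is the second risk. The fallback keeps the same bond and ring closure but moves initiation to an unhindered site by relay metathesis.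
- It sets out from enal 13. Wittig reaction with the ylide from (hex-5-en-1-yl)triphenylphosphonium bromide and NaN(SiMe3)2 should give the relay tetraene (3S,4R,5R)-1-[(1Z)-hepta-1,6-dien-1-yl]-4-methyl-3,4,5-tris(triethylsilyloxy)-2-[(triethylsilyloxy)methyl]cyclohex-1-ene F1.
- Selective primary desilylation as in step 13 gives the relay alcohol F2, esterification with 18 as in step 16 gives the relay ester F3, and Cp2TiMe2 methylenation as in step 17 gives the relay enol ether F4.
- With (H2IMes)(PCy3)Cl2Ru=CHPh the catalyst loads on the terminal alkene of F4 and expels cyclopentene. This places ruthenium on C4 without bimolecular initiation at the diene, and the alkylidene closes onto the enol ether. The fallback returns to the route at 21.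

**Step 17.** The most likely failure is attack of titanium species on the epoxide at 70 °C, or hydrolysis of the acid-labile acyclic enol ether during isolation. The fallback sets out from ester 19 and avoids the isolated enol ether. A reduced titanium ethylidene reagent (TiCl4, Zn, PbCl2, TMEDA, CH3CHBr2, THF/CH2Cl2, rt) should exchange with the vinyl group and then olefinate the ester carbonyl intramolecularly. This olefinic-ester cyclization forms the same C3=C4 bond and returns directly at 21; no new compound is made.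

**Step 11.** The most likely failure is enolization of the bis(α-silyloxy) ketone toward C8 followed by β-elimination of the C7 silyloxy group, or sluggish addition of the aldehyde enamine to the hindered ketone. The fallback sets out from nitrile 10 and replaces the aldol by a Horner–Wadsworth–Emmons closure.
- Deprotonation with LiN(iPr)2 and quenching with ClP(O)(OEt)2 gives the cyanophosphonate diethyl [(3R,4R,5S)-1-cyano-4-methyl-6-methylidene-3,4,5,7-tetrakis(triethylsilyloxy)heptyl]phosphonate F5.
- Ozonolysis as in step 10 gives the keto phosphonate F6.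
- LiCl and DBU in MeCN deprotonate only the acidic phosphonate carbon, and olefination of the ketone gives the unsaturated nitrile (3S,4R,5R)-4-methyl-3,4,5-tris(triethylsilyloxy)-2-[(triethylsilyloxy)methyl]cyclohex-1-ene-1-carbonitrile F7.
- iBu2AlH reduction returns to the route at 13.

**Step 22.** The most likely failure is slow acylation of the hindered C6 hydroxyl by the di-ortho-substituted aroyl chloride, leaving time for base-induced retro-aldol cleavage or acyl transfer to the C7 hydroxyl. The fallback changes the acyl donor to a benzodioxinone opened by the alkoxide.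
- It sets out from 24. Acetone, (CF3CO)2O and CF3CO2H give 7-hydroxy-2,2,5-trimethyl-4H-1,3-benzodioxin-4-one F8, and t-BuMe2SiCl with imidazole gives 7-(tert-butyldimethylsilyloxy)-2,2,5-trimethyl-4H-1,3-benzodioxin-4-one F9.
- The C6 alkoxide of 23 (NaN(SiMe3)2, THF, −78 °C) adds to the dioxinone carbonyl of F9 with loss of acetone, giving the mono-silylated ester (6R,7R)-7-hydroxy-7-methyl-3-[(2S,3R)-3-methyloxiran-2-yl]-8-oxo-5,6,7,8-tetrahydro-1H-isochromen-6-yl 4-(tert-butyldimethylsilyloxy)-2-hydroxy-6-methylbenzoate F10.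
- Bu4NF/AcOH returns to the route at 28.

## Further compounds

F1 | step 18 | (3S,4R,5R)-1-[(1Z)-hepta-1,6-dien-1-yl]-4-methyl-3,4,5-tris(triethylsilyloxy)-2-[(triethylsilyloxy)methyl]cyclohex-1-ene | CC[Si](CC)(CC)O[C@@H]1CC(/C=C\CCCC=C)=C(CO[Si](CC)(CC)CC)[C@H](O[Si](CC)(CC)CC)[C@]1(C)O[Si](CC)(CC)CC
F2 | step 18 | [(4R,5R,6S)-2-[(1Z)-hepta-1,6-dien-1-yl]-5-methyl-4,5,6-tris(triethylsilyloxy)cyclohex-1-en-1-yl]methanol | CC[Si](CC)(CC)O[C@@H]1CC(/C=C\CCCC=C)=C(CO)[C@H](O[Si](CC)(CC)CC)[C@]1(C)O[Si](CC)(CC)CC
F3 | step 18 | [(4R,5R,6S)-2-[(1Z)-hepta-1,6-dien-1-yl]-5-methyl-4,5,6-tris(triethylsilyloxy)cyclohex-1-en-1-yl]methyl (2S,3R)-3-methyloxirane-2-carboxylate | CC[Si](CC)(CC)O[C@@H]1CC(/C=C\CCCC=C)=C(COC(=O)[C@H]2O[C@@H]2C)[C@H](O[Si](CC)(CC)CC)[C@]1(C)O[Si](CC)(CC)CC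
F4 | step 18 | (2S,3R)-2-(1-{[(4R,5R,6S)-2-[(1Z)-hepta-1,6-dien-1-yl]-5-methyl-4,5,6-tris(triethylsilyloxy)cyclohex-1-en-1-yl]methoxy}ethenyl)-3-methyloxirane | CC[Si](CC)(CC)O[C@@H]1CC(/C=C\CCCC=C)=C(COC(=C)[C@H]2O[C@@H]2C)[C@H](O[Si](CC)(CC)CC)[C@]1(C)O[Si](CC)(CC)CC
F0 | step 17 | none | none
F5 | step 11 | diethyl [(3R,4R,5S)-1-cyano-4-methyl-6-methylidene-3,4,5,7-tetrakis(triethylsilyloxy)heptyl]phosphonate (epimers at C1) | CCOP(=O)(OCC)C(C#N)C[C@@H](O[Si](CC)(CC)CC)[C@@](C)(O[Si](CC)(CC)CC)[C@@H](O[Si](CC)(CC)CC)C(=C)CO[Si](CC)(CC)CC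
F6 | step 11 | diethyl [(3R,4R,5R)-1-cyano-4-methyl-6-oxo-3,4,5,7-tetrakis(triethylsilyloxy)heptyl]phosphonate (epimers at C1) | CCOP(=O)(OCC)C(C#N)C[C@@H](O[Si](CC)(CC)CC)[C@@](C)(O[Si](CC)(CC)CC)[C@@H](O[Si](CC)(CC)CC)C(=O)CO[Si](CC)(CC)CC
F7 | step 11 | (3S,4R,5R)-4-methyl-3,4,5-tris(triethylsilyloxy)-2-[(triethylsilyloxy)methyl]cyclohex-1-ene-1-carbonitrile | CC[Si](CC)(CC)O[C@@H]1CC(C#N)=C(CO[Si](CC)(CC)CC)[C@H](O[Si](CC)(CC)CC)[C@]1(C)O[Si](CC)(CC)CC
F8 | step 22 | 7-hydroxy-2,2,5-trimethyl-4H-1,3-benzodioxin-4-one | Cc1cc(O)cc2OC(C)(C)OC(=O)c12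
F9 | step 22 | 7-(tert-butyldimethylsilyloxy)-2,2,5-trimethyl-4H-1,3-benzodioxin-4-one | Cc1cc(O[Si](C)(C)C(C)(C)C)cc2OC(C)(C)OC(=O)c12
F10 | step 22 | (6R,7R)-7-hydroxy-7-methyl-3-[(2S,3R)-3-methyloxiran-2-yl]-8-oxo-5,6,7,8-tetrahydro-1H-isochromen-6-yl 4-(tert-butyldimethylsilyloxy)-2-hydroxy-6-methylbenzoate | Cc1cc(O[Si](C)(C)C(C)(C)C)cc(O)c1C(=O)O[C@@H]1CC2=C(COC([C@H]3O[C@@H]3C)=C2)C(=O)[C@]1(C)O
A1 | alternative 1 | 3-oxo-3,4-dihydro-1H-isochromene-7-carboxylic acid | O=C1Cc2ccc(cc2CO1)C(=O)O
A2 | alternative 1 | (6R,7S)-6,7-dihydroxy-3-oxo-3,4,6,7-tetrahydro-1H-isochromene-7-carboxylic acid | O[C@@H]1C=C2CC(=O)OCC2=C[C@@]1(O)C(=O)O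
A3 | alternative 2 | (2S,3R,8R)-2,3-bis(tert-butyldimethylsilyloxy)-1-iodo-3-methyl-8-[(2S,3R)-3-methyloxiran-2-yl]-8-(triethylsilyloxy)oct-5-yn-4-one | CC(C)(C)[Si](C)(C)O[C@@H]([C@@](C)(O[Si](C)(C)C(C)(C)C)C(=O)C#CC[C@@H](O[Si](CC)(CC)CC)[C@H]1O[C@@H]1C)CI
A4 | alternative 2 | (5R,6R)-5,6-bis(tert-butyldimethylsilyloxy)-2-iodo-6-methyl-3-{(2R)-2-[(2S,3R)-3-methyloxiran-2-yl]-2-(triethylsilyloxy)ethyl}cyclohex-2-en-1-one | CC(C)(C)[Si](C)(C)O[C@@H]1CC(C[C@@H](O[Si](CC)(CC)CC)[C@H]2O[C@@H]2C)=C(I)C(=O)[C@]1(C)O[Si](C)(C)C(C)(C)C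
A5 | alternative 3 | 1-[(6R,7S)-6-(tert-butyldimethylsilyloxy)-7-hydroxy-3-[(2S,3R)-3-methyloxiran-2-yl]-1,5,6,7-tetrahydrocyclopenta[c]pyran-7-yl]ethan-1-one | CC(C)(C)[Si](C)(C)O[C@@H]1CC2=C(COC([C@H]3O[C@@H]3C)=C2)[C@@]1(O)C(C)=O
A6 | alternative 3 | (6R,7R)-6-(tert-butyldimethylsilyloxy)-7-hydroxy-7-methyl-3-[(2S,3R)-3-methyloxiran-2-yl]-6,7-dihydro-1H-isochromen-8(5H)-one | CC(C)(C)[Si](C)(C)O[C@@H]1CC2=C(COC([C@H]3O[C@@H]3C)=C2)C(=O)[C@]1(C)O
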